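## The problem

Target 25 is a linear diarylheptanoid in which one oxygen atom is shared by C1 and C5, so that C1–C5 and this oxygen form an oxane. C1 bears ring A (3,4-dihydroxy-5-methoxyphenyl), C3 a free hydroxyl, and C5 the C6–C7 ethylene that ends in ring B (4-hydroxy-3-methoxyphenyl). The stereocentres C1 (S), C3 (R) and C5 (S) are separated by methylene groups and place all three substituents equatorial on one chair, the all-cis and thermodynamically preferred arrangement. Since no two centres are neighbours, one can steer another only through a six-membered ring or transition state, and at least one centre has to bring in the absolute configuration. Ring A is a catechol with a third oxygen beside it and oxidises readily once free, most of all in base; the C1–O bond is a benzylic ether of an electron-rich arene and can ionise in acid or be cut by hydrogenolysis. The phenols therefore stay masked until the last step, and that step has to be neutral. The feature that opens an enzymatic entry is the segment C1–C6: oxygen on C1, C3 and C5 with CH2 at C2 and C4 is the pattern of a 2,4-dideoxyhexose, which an acetaldehyde-dependent aldolase builds from three two-carbon aldehydes, the first of which can carry a leaving group that ends up on C6. The enzyme gives C3 in the sense of 25 but C5 in the opposite sense, so a synthesis built on it must replace the C5 oxygen by the C1 oxygen with inversion.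

## Retrosynthesis

**Unmasking.** The three phenols of 25 are carried as benzyl ethers and C6–C7 as an alkene, so that a single neutral hydrogenation of 24 forms no skeletal bond but removes four sites of unsaturation or protection at once. The C3 hydroxyl of 24 is carried as the silyl ether 23, because a fluoride deprotection is best done while no free catechol is present. The forward reactions must leave the benzylic C1–O bond intact.

**C6=C7.** Cutting 23 at the alkene gives the oxane aldehyde 18 and the ring B ylide 22, made in the flask from phosphonium salt 21, which comes from alcohol 20 and aldehyde 19. The neighbouring cuts, C5–C6 or C7–aryl, would need sp3–sp3 couplings beside an ether oxygen. The olefination joins two fragments of comparable size, the alkene geometry is irrelevant, and ring B arrives late. Aldehyde 18 comes from the primary alcohol 17 by oxidation; its α-centre is equatorial, so epimerisation has no driving force.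

**C5–O.** The oxane of 17 is opened at the C5–O bond to give the epoxy alcohol 16. The alternative ring cut at C1–O would keep the enzyme's C5 configuration and lead to the C3/C5-trans oxane. Opening a C5–C6 epoxide at C5 by the C1 hydroxyl inverts C5 and at the same time leaves C6 as the hydroxymethyl handle. The precursor is acyclic, and the forward step must be 6-exo, SN2-like and mild enough not to ionise C1.

**C1–H, C6–O and C1–aryl.** The C1 carbinol of 16 is traced to the aryl ketone 15, because an aryl alkyl ketone is the ideal substrate for a catalyst-controlled reduction and the C3 centre is too remote to be relied on. The epoxide of 15 comes from the chlorohydrin 14, the open-chain tautomer of hemiketal 13, with the C5–O bond untouched. Adduct 13 is cut at the C1–aryl bond into lactone 7 and aryllithium 12. A cut at C1–C2 instead would discard two carbons that the aldolase supplies. Aryllithium 12 comes from bromide 11, made from catechol 10 and the commercial aldehyde 8. The forward addition must stop after one aryl group, which the lactone oxidation level ensures.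

**Adjusting the aldolase product.** Lactone 7 is the silyl ether of hydroxy lactone 6, the oxidation product of lactol 5. The lactone makes C1 an acylating carbon and the silyl group keeps the C3 oxygen out of every later step. No skeletal bond changes.

**C4–C5 and C2–C3.** Lactol 5 is cut into chloroacetaldehyde 1 and two molecules of acetaldehyde 2, through the mono-adduct 3 and the open-chain diol aldehyde 4. No chemical aldol sequence reaches the same skeleton with two carbinol centres, in water, without protecting groups or a chiral reagent. The precursors are the simplest possible. The forward step must add exactly two donors and give C3 (R) and C5 (S).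

## Roads not taken

**Alternative 1:** The chain is cut at C2–C3 and C3–C4, with C3 as a silyl dithiane linchpin A4, C1–C2 as the ring A aryl oxirane A2 and C4–C7 as the ring B oxirane A3. In the forward step lithiated A4 opens A2 at its CH2, a 1,4-shift of silicon from carbon to the new alkoxide (Brook rearrangement, released by a strongly coordinating cosolvent) regenerates a dithiane anion, and this opens A3 to give A1.
- Merits: the whole C1–C7 chain with both rings is assembled in one flask, and C1 and C5 each come from their own enantiopure epoxide, so no relay of stereochemistry is needed.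
- Weak points: A2 is an electron-rich aryl oxirane, for which benzylic attack and rearrangement compete with opening at CH2. Two epoxides need separate asymmetric preparation. C3 emerges as a masked ketone that must be freed from sulfur in the presence of electron-rich arenes and then reduced selectively. A1 carries C5 in the sense opposite to 25, so the oxane must be closed by displacement of a secondary sulfonate at C5, where elimination competes.
- Comparison: alternative 1 is more convergent and probably shorter in its longest linear sequence. The chosen plan sets against this two stereocentres from one catalytic step on bulk aldehydes, C3 at the carbinol level from the outset, no sulfur to remove, and an invertive closure that is an epoxide opening, not a sulfonate displacement.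

**Alternative 2:** The cut is C1–C2 together with the ring. The precursor A6 is the C5 carbinol as its ring A benzyl ether, with an enol acetate at C3 and ring B as a pivalate. In the forward step a high-potential quinone oxidant abstracts hydride from the ring A benzylic CH2, and the oxocarbenium ion is captured by the enol acetate through a chair to give the 2,6-cis oxanone A5.
- Merits: ring, C1–C2 bond and the C1 centre form in one step under substrate control from C5 alone. C3 would follow by equatorial-selective hydride reduction. No inversion is needed and ring B is present from the start. In step count this is the best of the four plans.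
- Weak points: the hydride abstraction depends on the donor strength of ring A, whose para oxygen is flanked on both sides and twisted out of conjugation. The substrate also carries other benzylic C–H bonds (the phenol benzyl ethers, C7, and C1–H of the product), so over-oxidation is a concern. C5 still needs its own asymmetric step.
- Comparison: alternative 2 is shorter and its stereochemical relay is more economical. The chosen plan avoids an oxidation whose selectivity rests on this particular arene, takes the absolute configuration from an enzyme, and uses only standard polar steps afterwards.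

**Alternative 3:** The cut is C5–C6. The precursor A8 is an oxane with C1 and C3 in place, a phenylselenide at C5 and the ring B alkyne tethered to the C3 oxygen through a dimethylsilyl group. Under tin hydride chain conditions the C5 radical adds to the silicon-bound alkyne carbon and closes the cis-fused siloxane A7, from which silicon is later removed and the alkene reduced.
- Merits: C5 is set from C3 by the tether, C5–C6 forms with ring B already attached, and no aldehyde or olefination is needed. In this last respect it is better than the chosen plan.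
- Weak points: the cis-fused bicycle needs the C3–O and C5–C6 bonds both axial, which forces the C1 aryl group axial or the oxane into a boat. Tin and selenium reagents are required. A8 already contains the ring and two stereocentres, so most of the problem is moved into its preparation.
- Comparison: both plans set C5 by an intramolecular event of comparable reliability. The chosen plan does it on a strain-free chair and solves the origin of C1–C6 and of two stereocentres in the same stroke.

Key step: step 1

Assumptions: adduct 13 is written as the cyclic hemiketal although it equilibrates with its open-chain tautomer 14, and either form enters step 7. Aldehyde 19, the benzyl ether of vanillin, is taken as purchased.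

## Steps

Step 1
Reactants: 1 chloroacetaldehyde; 2 acetaldehyde (two equivalents)
Product: 5 (4R,6S)-6-(chloromethyl)oxane-2,4-diol as an anomeric mixture, via (S)-4-chloro-3-hydroxybutanal 3 (not isolated), via (3R,5S)-6-chloro-3,5-dihydroxyhexanal 4 (not isolated)
Conditions: 2-deoxy-D-ribose-5-phosphate aldolase (E. coli, cell-free lysate), aqueous buffer pH 7.3, rt, slow co-feed of 1 and 2
Reagents that add atoms: none
Why: The active-site lysine condenses with 2 to an iminium ion that tautomerises to an enamine, which adds to the carbonyl of 1 on the one face the active site leaves open; hydrolysis releases 3 with C5 set as (S). Aldehyde 3 is itself an acceptor and takes a second enamine, which forms C2–C3 and sets C3 as (R) in 4. The closest known reaction type is the sequential aldolase addition of two acetaldehyde units to an α-substituted acetaldehyde, as used for statin side chains. The only ring closed is the hemiacetal: the C5 hydroxyl of 4 adds to the C1 aldehyde in a reversible, non-enzymatic 6-exo-trig closure that sets no lasting centre. Both new stereocentres are controlled by the enzyme alone, with no help from the substrate. The step needs three selectivities: 2 as the only donor, 1 as the first acceptor, and a stop after two additions. The donor site takes 2 but not the chloro aldehyde, the inductively activated carbonyl of 1 outruns self-addition of 2 when both are fed slowly, and cyclisation to 5 removes the free aldehyde that a third addition would need.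

Step 2
Reactants: 5 (4R,6S)-6-(chloromethyl)oxane-2,4-diol
Product: 6 (4R,6S)-6-(chloromethyl)-4-hydroxyoxan-2-one
Conditions: Br2, BaCO3, H2O, rt
Reagents that add atoms: none
Why: Bromine-water oxidation of a hemiacetal to the lactone, the classical aldose to aldonolactone conversion; the secondary carbinol and both stereocentres are not touched.

Step 3
Reactants: 6 (4R,6S)-6-(chloromethyl)-4-hydroxyoxan-2-one
Product: 7 (4R,6S)-4-[(tert-butyldimethylsilyl)oxy]-6-(chloromethyl)oxan-2-one
Conditions: TBSCl, imidazole, DMF, rt
Reagents that add atoms: tert-butyldimethylsilyl chloride, CC(C)(C)[Si](C)(C)Cl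
Why: Standard silylation of a secondary alcohol; imidazole is too weak a base to cause β-elimination of the β-oxygenated lactone.

Step 4
Reactants: 8 5-bromo-2-hydroxy-3-methoxybenzaldehyde
Product: 10 5-bromo-3-methoxybenzene-1,2-diol, via aryl formate 9 (not isolated)
Conditions: H2O2 (30% aq), NaOH, H2O, 0 °C to rt, N2; then HCl
Reagents that add atoms: hydrogen peroxide, OO
Why: Dakin oxidation: hydroperoxide adds to the aldehyde of the ortho-hydroxybenzaldehyde, the electron-rich aryl group migrates to oxygen, and the formate 9 is hydrolysed in the basic medium.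

Step 5
Reactants: 10 5-bromo-3-methoxybenzene-1,2-diol
Product: 11 1,2-bis(benzyloxy)-5-bromo-3-methoxybenzene
Conditions: BnBr, K2CO3, DMF, 60 °C, N2
Reagents that add atoms: benzyl bromide, BrCc1ccccc1
Why: Williamson etherification of both phenols; the benzyl ethers survive organolithium, base, mild acid, borane and fluoride and leave in the final hydrogenation.

Step 6
Reactants: 11 1,2-bis(benzyloxy)-5-bromo-3-methoxybenzene; 7 (4R,6S)-4-[(tert-butyldimethylsilyl)oxy]-6-(chloromethyl)oxan-2-one
Product: 13 (4R,6S)-2-[3,4-bis(benzyloxy)-5-methoxyphenyl]-4-[(tert-butyldimethylsilyl)oxy]-6-(chloromethyl)oxan-2-ol as a mixture at C2, via aryllithium 12 (not isolated)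
Conditions: 11, n-BuLi, THF, −78 °C; then 7, −78 °C; aq NH4Cl at −78 °C
Reagents that add atoms: none
Why: Bromine–lithium exchange followed by addition of the aryllithium to the lactone carbonyl, as in C-aryl glycoside synthesis; the lithium hemiketalate is stable at −78 °C, so only one aryl group adds, and the primary chloride is inert at this temperature.

Step 7
Reactants: 13 (4R,6S)-2-[3,4-bis(benzyloxy)-5-methoxyphenyl]-4-[(tert-butyldimethylsilyl)oxy]-6-(chloromethyl)oxan-2-ol
Product: 15 (3R)-1-[3,4-bis(benzyloxy)-5-methoxyphenyl]-3-[(tert-butyldimethylsilyl)oxy]-4-[(2S)-oxiran-2-yl]butan-1-one, via open-chain chlorohydrin ketone 14 (not isolated)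
Conditions: K2CO3, MeOH, 0 °C to rt
Reagents that add atoms: none
Why: Base opens the hemiketal to the δ-hydroxy ketone 14, whose C5 alkoxide displaces the neighbouring primary chloride (intramolecular Williamson reaction, 3-exo-tet). The C5–O bond is not broken, so C5 keeps its configuration, and the irreversible closure drains the ring–chain equilibrium.

Step 8
Reactants: 15 (3R)-1-[3,4-bis(benzyloxy)-5-methoxyphenyl]-3-[(tert-butyldimethylsilyl)oxy]-4-[(2S)-oxiran-2-yl]butan-1-one
Product: 16 (1S,3S)-1-[3,4-bis(benzyloxy)-5-methoxyphenyl]-3-[(tert-butyldimethylsilyl)oxy]-4-[(2S)-oxiran-2-yl]butan-1-ol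
Conditions: (R)-2-methyl-CBS-oxazaborolidine [(3aR)-1-methyl-3,3-diphenyltetrahydro-1H,3H-pyrrolo[1,2-c][1,3,2]oxazaborole] (20 mol%), BH3·SMe2, THF, −20 °C; MeOH quench
Reagents that add atoms: none
Why: Corey–Bakshi–Shibata reduction of an aryl alkyl ketone: the catalyst binds borane and the ketone with the aryl group as the large substituent, and the (R)-catalyst delivers hydride to the face that gives the (S)-carbinol. The silyl ether at C3 does not chelate, so the reagent decides; C3 is unchanged in space and only its descriptor changes.

Step 9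
Reactants: 16 (1S,3S)-1-[3,4-bis(benzyloxy)-5-methoxyphenyl]-3-[(tert-butyldimethylsilyl)oxy]-4-[(2S)-oxiran-2-yl]butan-1-ol
Product: 17 [(2R,4S,6S)-6-[3,4-bis(benzyloxy)-5-methoxyphenyl]-4-[(tert-butyldimethylsilyl)oxy]oxan-2-yl]methanol
Conditions: (1S)-10-camphorsulfonic acid (10 mol%), CH2Cl2, 0 °C
Reagents that add atoms: none
Why: Acid-catalysed 6-exo-tet opening of the epoxide by the C1 hydroxyl at C5 with SN2 inversion, through a chair with aryl, silyloxy and the forming hydroxymethyl all equatorial, which gives the all-cis oxane. The 7-endo path to C6 is disfavoured by ring size and by the lower cation character of the primary carbon, and every other oxygen is capped.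

Step 10
Reactants: 17 [(2R,4S,6S)-6-[3,4-bis(benzyloxy)-5-methoxyphenyl]-4-[(tert-butyldimethylsilyl)oxy]oxan-2-yl]methanol
Product: 18 (2R,4S,6S)-6-[3,4-bis(benzyloxy)-5-methoxyphenyl]-4-[(tert-butyldimethylsilyl)oxy]oxane-2-carbaldehyde
Conditions: Dess–Martin periodinane, CH2Cl2, 0 °C to rt; used crude
Reagents that add atoms: none
Why: Dess–Martin oxidation of a primary alcohol stops at the aldehyde under near-neutral conditions; the formyl group is equatorial, so the α-centre has no tendency to epimerise.

Step 11
Reactants: 19 4-(benzyloxy)-3-methoxybenzaldehyde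
Product: 20 [4-(benzyloxy)-3-methoxyphenyl]methanol
Conditions: NaBH4, MeOH, 0 °C
Reagents that add atoms: none
Why: Borohydride reduction of an aromatic aldehyde to the benzylic alcohol.

Step 12
Reactants: 20 [4-(benzyloxy)-3-methoxyphenyl]methanol
Product: 21 {[4-(benzyloxy)-3-methoxyphenyl]methyl}triphenylphosphonium bromide
Conditions: Ph3P·HBr, MeCN, reflux
Reagents that add atoms: triphenylphosphine hydrobromide, [Br-].c1ccc(cc1)[PH+](c1ccccc1)c1ccccc1
Why: Direct conversion of a para-alkoxybenzyl alcohol into its phosphonium salt: the protonated hydroxyl leaves with help from the para oxygen and triphenylphosphine captures the benzylic carbon.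

Step 13
Reactants: 21 {[4-(benzyloxy)-3-methoxyphenyl]methyl}triphenylphosphonium bromide; 18 (2R,4S,6S)-6-[3,4-bis(benzyloxy)-5-methoxyphenyl]-4-[(tert-butyldimethylsilyl)oxy]oxane-2-carbaldehyde
Product: 23 (2S,4R,6R)-2-[3,4-bis(benzyloxy)-5-methoxyphenyl]-6-{2-[4-(benzyloxy)-3-methoxyphenyl]ethenyl}-4-[(tert-butyldimethylsilyl)oxy]oxane as an E/Z mixture, via phosphorus ylide 22 (not isolated)
Conditions: 21, NaN(SiMe3)2, THF, 0 °C; then 18, −78 °C to rt
Reagents that add atoms: none
Why: Wittig olefination with a semi-stabilised benzylic ylide; the mixed alkene geometry does not matter because the double bond is hydrogenated, and the cold addition limits enolisation of the α-alkoxy aldehyde.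

Step 14
Reactants: 23 (2S,4R,6R)-2-[3,4-bis(benzyloxy)-5-methoxyphenyl]-6-{2-[4-(benzyloxy)-3-methoxyphenyl]ethenyl}-4-[(tert-butyldimethylsilyl)oxy]oxane
Product: 24 (2S,4R,6R)-2-[3,4-bis(benzyloxy)-5-methoxyphenyl]-6-{2-[4-(benzyloxy)-3-methoxyphenyl]ethenyl}oxan-4-ol as an E/Z mixture
Conditions: Bu4NF, THF, rt
Reagents that add atoms: none
Why: Fluoride cleavage of a secondary silyl ether; it is done while all phenols are still benzylated, so no catechol meets the basic fluoride.

Step 15
Reactants: 24 (2S,4R,6R)-2-[3,4-bis(benzyloxy)-5-methoxyphenyl]-6-{2-[4-(benzyloxy)-3-methoxyphenyl]ethenyl}oxan-4-ol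
Product: 25 (2S,4R,6S)-2-(3,4-dihydroxy-5-methoxyphenyl)-6-[2-(4-hydroxy-3-methoxyphenyl)ethyl]oxan-4-ol
Conditions: H2 (1 atm), Pd/C, EtOAc–MeOH, rt
Reagents that add atoms: none
Why: Catalytic hydrogenation saturates the disubstituted alkene and hydrogenolyses the three aryl benzyl ethers, which are cleaved much faster than a dialkyl benzylic ether such as C1–O. No stereocentre is touched, and the C5 descriptor changes from R to S only because the side chain loses its double bond.

## Compound list

1 | chloroacetaldehyde | ClCC=O | starting material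
2 | acetaldehyde | CC=O | starting material
3 | (S)-4-chloro-3-hydroxybutanal | ClC[C@@H](O)CC=O | intermediate
4 | (3R,5S)-6-chloro-3,5-dihydroxyhexanal | ClC[C@@H](O)C[C@@H](O)CC=O | intermediate
5 | (4R,6S)-6-(chloromethyl)oxane-2,4-diol, anomeric mixture | ClC[C@@H]1C[C@@H](O)CC(O)O1 | intermediate
6 | (4R,6S)-6-(chloromethyl)-4-hydroxyoxan-2-one | ClC[C@@H]1C[C@@H](O)CC(=O)O1 | intermediate
7 | (4R,6S)-4-[(tert-butyldimethylsilyl)oxy]-6-(chloromethyl)oxan-2-one | ClC[C@@H]1C[C@@H](O[Si](C)(C)C(C)(C)C)CC(=O)O1 | intermediate
8 | 5-bromo-2-hydroxy-3-methoxybenzaldehyde | COc1cc(Br)cc(C=O)c1O | starting material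
9 | 5-bromo-2-hydroxy-3-methoxyphenyl formate | COc1cc(Br)cc(OC=O)c1O | intermediate
10 | 5-bromo-3-methoxybenzene-1,2-diol | COc1cc(Br)cc(O)c1O | intermediate
11 | 1,2-bis(benzyloxy)-5-bromo-3-methoxybenzene | COc1cc(Br)cc(OCc2ccccc2)c1OCc1ccccc1 | intermediate
12 | [3,4-bis(benzyloxy)-5-methoxyphenyl]lithium | [Li]c1cc(OC)c(OCc2ccccc2)c(OCc2ccccc2)c1 | intermediate
13 | (4R,6S)-2-[3,4-bis(benzyloxy)-5-methoxyphenyl]-4-[(tert-butyldimethylsilyl)oxy]-6-(chloromethyl)oxan-2-ol, mixture at C2 | ClC[C@@H]1C[C@@H](O[Si](C)(C)C(C)(C)C)CC(O)(c2cc(OCc3ccccc3)c(OCc3ccccc3)c(OC)c2)O1 | intermediate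
14 | (3R,5S)-1-[3,4-bis(benzyloxy)-5-methoxyphenyl]-3-[(tert-butyldimethylsilyl)oxy]-6-chloro-5-hydroxyhexan-1-one | ClC[C@@H](O)C[C@@H](O[Si](C)(C)C(C)(C)C)CC(=O)c1cc(OCc2ccccc2)c(OCc2ccccc2)c(OC)c1 | intermediate
15 | (3R)-1-[3,4-bis(benzyloxy)-5-methoxyphenyl]-3-[(tert-butyldimethylsilyl)oxy]-4-[(2S)-oxiran-2-yl]butan-1-one | C1[C@@H](O1)C[C@@H](O[Si](C)(C)C(C)(C)C)CC(=O)c2cc(OCc3ccccc3)c(OCc3ccccc3)c(OC)c2 | intermediate
16 | (1S,3S)-1-[3,4-bis(benzyloxy)-5-methoxyphenyl]-3-[(tert-butyldimethylsilyl)oxy]-4-[(2S)-oxiran-2-yl]butan-1-ol | C1[C@@H](O1)C[C@@H](O[Si](C)(C)C(C)(C)C)C[C@H](O)c2cc(OCc3ccccc3)c(OCc3ccccc3)c(OC)c2 | intermediate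
17 | [(2R,4S,6S)-6-[3,4-bis(benzyloxy)-5-methoxyphenyl]-4-[(tert-butyldimethylsilyl)oxy]oxan-2-yl]methanol | OC[C@H]1C[C@@H](O[Si](C)(C)C(C)(C)C)C[C@@H](c2cc(OCc3ccccc3)c(OCc3ccccc3)c(OC)c2)O1 | intermediate
18 | (2R,4S,6S)-6-[3,4-bis(benzyloxy)-5-methoxyphenyl]-4-[(tert-butyldimethylsilyl)oxy]oxane-2-carbaldehyde | O=C[C@H]1C[C@@H](O[Si](C)(C)C(C)(C)C)C[C@@H](c2cc(OCc3ccccc3)c(OCc3ccccc3)c(OC)c2)O1 | intermediate
19 | 4-(benzyloxy)-3-methoxybenzaldehyde | COc1cc(C=O)ccc1OCc1ccccc1 | starting material
20 | [4-(benzyloxy)-3-methoxyphenyl]methanol | COc1cc(CO)ccc1OCc1ccccc1 | intermediate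
21 | {[4-(benzyloxy)-3-methoxyphenyl]methyl}triphenylphosphonium bromide | COc1cc(C[P+](c2ccccc2)(c2ccccc2)c2ccccc2)ccc1OCc1ccccc1.[Br-] | intermediate
22 | {[4-(benzyloxy)-3-methoxyphenyl]methylidene}triphenylphosphorane | COc1cc(C=P(c2ccccc2)(c2ccccc2)c2ccccc2)ccc1OCc1ccccc1 | intermediate
23 | (2S,4R,6R)-2-[3,4-bis(benzyloxy)-5-methoxyphenyl]-6-{2-[4-(benzyloxy)-3-methoxyphenyl]ethenyl}-4-[(tert-butyldimethylsilyl)oxy]oxane, E/Z mixture | COc1cc(C=C[C@H]2C[C@@H](O[Si](C)(C)C(C)(C)C)C[C@@H](c3cc(OCc4ccccc4)c(OCc4ccccc4)c(OC)c3)O2)ccc1OCc1ccccc1 | intermediate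
24 | (2S,4R,6R)-2-[3,4-bis(benzyloxy)-5-methoxyphenyl]-6-{2-[4-(benzyloxy)-3-methoxyphenyl]ethenyl}oxan-4-ol, E/Z mixture | COc1cc(C=C[C@H]2C[C@@H](O)C[C@@H](c3cc(OCc4ccccc4)c(OCc4ccccc4)c(OC)c3)O2)ccc1OCc1ccccc1 | intermediate
25 | (2S,4R,6S)-2-(3,4-dihydroxy-5-methoxyphenyl)-6-[2-(4-hydroxy-3-methoxyphenyl)ethyl]oxan-4-ol | COc1cc(CC[C@H]2C[C@@H](O)C[C@@H](c3cc(O)c(O)c(OC)c3)O2)ccc1O | target

## Step count and least certain steps

Total: 15 steps (the key step, ten further steps on the main line, two for bromide 11, two for salt 21). Longest linear sequence: 11 steps, from 1 and 2 through steps 1, 2, 3, 6, 7, 8, 9, 10, 13, 14 and 15 to 25.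

**Step 1 (key step).** The likely failure is loss of enzyme activity during the run, because both aldehydes modify surface and active-site lysines and the chloro aldehyde is also an alkylating agent; the reaction then stalls at the mono-adduct or is overtaken by self-addition of acetaldehyde. The fallback abandons the enzymatic construction and builds the same lactone by known ester chemistry. It does not set out from 1 and 2 but from commercial ethyl (S)-4-chloro-3-hydroxybutanoate F1. A Claisen condensation of F1 with the lithium enolate of tert-butyl acetate (LiN(iPr)2, THF, −78 to −40 °C) would give tert-butyl (5S)-6-chloro-5-hydroxy-3-oxohexanoate F2. A Narasaka–Prasad reduction (Et2BOMe, NaBH4, THF–MeOH, −78 °C) would deliver hydride syn to the C5 hydroxyl and give tert-butyl (3R,5S)-6-chloro-3,5-dihydroxyhexanoate F3. Trifluoroacetic acid in CH2Cl2 would cleave the ester and close the lactone, and the route is rejoined at 6.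

**Step 6.** The aryllithium may act as a base, deprotonating the lactone α-CH2, after which the enolate expels the C3 silyloxy group; or the tetrahedral adduct may collapse before the quench and take a second aryl group. The fallback sets out from 7 and changes the acyl acceptor. Opening 7 with MeNH(OMe)·HCl and Me3Al in CH2Cl2 would give (3R,5S)-3-[(tert-butyldimethylsilyl)oxy]-6-chloro-5-hydroxy-N-methoxy-N-methylhexanamide F4. Brief treatment with K2CO3 in MeOH would close it to (3R)-3-[(tert-butyldimethylsilyl)oxy]-N-methoxy-N-methyl-4-[(2S)-oxiran-2-yl]butanamide F5. Addition of 12 at −78 °C to this chelating amide would stop at the ketone, and the route is rejoined at 15; the hemiketal 13 is bypassed.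

**Step 7.** Carbonate in methanol may enolise the aryl ketone of 14 and trigger E1cB loss of the C3 silyloxy group faster than the alkoxide closes the epoxide, or the silyl group may migrate between the C3 and C5 oxygens. The fallback sets out from 13 and forms the epoxide while no ketone is present. NaBH4 in MeOH would reduce the open form to (3S,5S)-1-[3,4-bis(benzyloxy)-5-methoxyphenyl]-3-[(tert-butyldimethylsilyl)oxy]-6-chlorohexane-1,5-diol F6 as both C1 epimers. K2CO3 in MeOH would then close (3S)-1-[3,4-bis(benzyloxy)-5-methoxyphenyl]-3-[(tert-butyldimethylsilyl)oxy]-4-[(2S)-oxiran-2-yl]butan-1-ol F7, again as both C1 epimers. Dess–Martin oxidation of the benzylic carbinol would return the route to 15.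

**Step 8.** Facial selectivity may be poor if the C3 centre opposes the catalyst or if uncatalysed borane reduction competes. The fallback sets out from 15 and moves the stereochemical decision into a ring. A catalytic sulfonic acid in CH2Cl2 would let the carbonyl oxygen open the epoxide at C5 with inversion and the freed C6 oxygen close onto C1, giving the bicyclic ketal (1R,3R,5R)-5-[3,4-bis(benzyloxy)-5-methoxyphenyl]-3-[(tert-butyldimethylsilyl)oxy]-6,8-dioxabicyclo[3.2.1]octane F8. Et3SiH with Me3SiOTf at −78 °C would ionise the C1–O bond to the C6 oxygen and reduce the six-membered oxocarbenium ion by axial hydride attack, placing the aryl group equatorial and cis to the hydroxymethyl group. The route is rejoined at 17, and step 9 is bypassed as well. Its own weakness is that the silyloxy group is held axial in F8.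

**Step 15.** Prolonged exposure to the catalyst, needed for the hindered central benzyl ether of ring A, may cut the benzylic C1–O bond of the oxane, or the allylic C5–O bond before the alkene is saturated. The fallback sets out from 24 and separates the two tasks without a metal surface. Diimide (2-nitrobenzenesulfonyl hydrazide, Et3N, CH2Cl2, rt) would reduce the alkene to (2S,4R,6S)-2-[3,4-bis(benzyloxy)-5-methoxyphenyl]-6-{2-[4-(benzyloxy)-3-methoxyphenyl]ethyl}oxan-4-ol F9. BCl3 with pentamethylbenzene as cation scavenger in CH2Cl2 at −78 °C would then remove the three aryl benzyl ethers while leaving the methyl ethers, and the route is rejoined at 25.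

## Further compounds

F1 | step 1 | ethyl (S)-4-chloro-3-hydroxybutanoate | ClC[C@@H](O)CC(=O)OCC
F2 | step 1 | tert-butyl (5S)-6-chloro-5-hydroxy-3-oxohexanoate | ClC[C@@H](O)CC(=O)CC(=O)OC(C)(C)C
F3 | step 1 | tert-butyl (3R,5S)-6-chloro-3,5-dihydroxyhexanoate | ClC[C@@H](O)C[C@@H](O)CC(=O)OC(C)(C)C
F4 | step 6 | (3R,5S)-3-[(tert-butyldimethylsilyl)oxy]-6-chloro-5-hydroxy-N-methoxy-N-methylhexanamide | ClC[C@@H](O)C[C@@H](O[Si](C)(C)C(C)(C)C)CC(=O)N(C)OC
F5 | step 6 | (3R)-3-[(tert-butyldimethylsilyl)oxy]-N-methoxy-N-methyl-4-[(2S)-oxiran-2-yl]butanamide | C1[C@@H](O1)C[C@@H](O[Si](C)(C)C(C)(C)C)CC(=O)N(C)OC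
F6 | step 7 | (3S,5S)-1-[3,4-bis(benzyloxy)-5-methoxyphenyl]-3-[(tert-butyldimethylsilyl)oxy]-6-chlorohexane-1,5-diol, both C1 epimers | ClC[C@@H](O)C[C@@H](O[Si](C)(C)C(C)(C)C)CC(O)c1cc(OCc2ccccc2)c(OCc2ccccc2)c(OC)c1
F7 | step 7 | (3S)-1-[3,4-bis(benzyloxy)-5-methoxyphenyl]-3-[(tert-butyldimethylsilyl)oxy]-4-[(2S)-oxiran-2-yl]butan-1-ol, both C1 epimers | C1[C@@H](O1)C[C@@H](O[Si](C)(C)C(C)(C)C)CC(O)c2cc(OCc3ccccc3)c(OCc3ccccc3)c(OC)c2
F8 | step 8 | (1R,3R,5R)-5-[3,4-bis(benzyloxy)-5-methoxyphenyl]-3-[(tert-butyldimethylsilyl)oxy]-6,8-dioxabicyclo[3.2.1]octane | C1O[C@]2(c3cc(OCc4ccccc4)c(OCc4ccccc4)c(OC)c3)C[C@H](O[Si](C)(C)C(C)(C)C)C[C@H]1O2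
F9 | step 15 | (2S,4R,6S)-2-[3,4-bis(benzyloxy)-5-methoxyphenyl]-6-{2-[4-(benzyloxy)-3-methoxyphenyl]ethyl}oxan-4-ol | COc1cc(CC[C@H]2C[C@@H](O)C[C@@H](c3cc(OCc4ccccc4)c(OCc4ccccc4)c(OC)c3)O2)ccc1OCc1ccccc1
A1 | alternative 1 | (2R)-4-[4-(benzyloxy)-3-methoxyphenyl]-1-{2-[(2S)-2-[3,4-bis(benzyloxy)-5-methoxyphenyl]-2-[(tert-butyldimethylsilyl)oxy]ethyl]-1,3-dithian-2-yl}butan-2-ol | COc1cc(CC[C@@H](O)CC2(SCCCS2)C[C@@H](c2cc(OCc3ccccc3)c(OCc3ccccc3)c(OC)c2)O[Si](C)(C)C(C)(C)C)ccc1OCc1ccccc1
A2 | alternative 1 | (R)-2-[3,4-bis(benzyloxy)-5-methoxyphenyl]oxirane | C1[C@@H](c2cc(OCc3ccccc3)c(OCc3ccccc3)c(OC)c2)O1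
A3 | alternative 1 | (R)-2-{2-[4-(benzyloxy)-3-methoxyphenyl]ethyl}oxirane | COc1cc(CC[C@@H]2CO2)ccc1OCc1ccccc1
A4 | alternative 1 | 2-(tert-butyldimethylsilyl)-1,3-dithiane | CC(C)(C)[Si](C)(C)C1SCCCS1
A5 | alternative 2 | 4-{2-[(2S,6S)-6-[3,4-bis(benzyloxy)-5-methoxyphenyl]-4-oxooxan-2-yl]ethyl}-2-methoxyphenyl 2,2-dimethylpropanoate | COc1cc(CC[C@H]2CC(=O)C[C@@H](c3cc(OCc4ccccc4)c(OCc4ccccc4)c(OC)c3)O2)ccc1OC(=O)C(C)(C)C
A6 | alternative 2 | 4-[(3S)-5-acetoxy-3-{[3,4-bis(benzyloxy)-5-methoxyphenyl]methoxy}hex-5-en-1-yl]-2-methoxyphenyl 2,2-dimethylpropanoate | COc1cc(CC[C@@H](CC(=C)OC(C)=O)OCc2cc(OCc3ccccc3)c(OCc3ccccc3)c(OC)c2)ccc1OC(=O)C(C)(C)C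
A7 | alternative 3 | (7S)-7-[3,4-bis(benzyloxy)-5-methoxyphenyl]-4-[4-(benzyloxy)-3-methoxybenzylidene]-3,3-dimethyl-2,6-dioxa-3-silabicyclo[3.3.1]nonane, siloxane bridge cis to the aryl group, alkene geometry mixed | COc1cc(C=C3[C@H]2C[C@@H](O[Si]3(C)C)C[C@@H](c4cc(OCc5ccccc5)c(OCc5ccccc5)c(OC)c4)O2)ccc1OCc1ccccc1
A8 | alternative 3 | {[4-(benzyloxy)-3-methoxyphenyl]ethynyl}{[(2S,4S)-2-[3,4-bis(benzyloxy)-5-methoxyphenyl]-6-(phenylselanyl)oxan-4-yl]oxy}dimethylsilane, mixture at C6 | COc1cc(C#C[Si](C)(C)O[C@H]2C[C@@H](c3cc(OCc4ccccc4)c(OCc4ccccc4)c(OC)c3)OC([Se]c3ccccc3)C2)ccc1OCc1ccccc1
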